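Solve the late end first, I told myself, then the early end, and join them.

the same everywhere: impurity 2.2 µM
- larch: starting material 20 mM; second substrate 17 mM; free enzyme 4 µM; run made earlier
- elm: starting material 20 mM; second substrate 26 mM; free enzyme 4 µM; run made earlier
- oak: starting material 40 mM; second substrate 12 mM; free enzyme 4 µM; run made earlier
- flask: starting material 20 mM; second substrate 12.0 mM; free enzyme 4.0 µM; time 10 min

- larch (time / min: target / %, starting material / %): 0.417: 28.0, 71.6; 1.33: 59.6, 40.6; 2.50: 76.2, 23.5; 3.00: 79.9, 20.2; 5.00: 84.8, 15.8; 6.00: 85.5, 16.2; 8.00: 85.7, 14.7
- elm (time / min: target / %, starting material / %): 0.667: 45.6, 54.7; 1.00: 58.7, 40.6; 1.33: 69.7, 31.1; 2.50: 91.2, 9.6; 3.00: 95.7, 5.8; 5.00: 99.4, 0; 8.00: 99.8, 0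
- oak (time / min: target / %, starting material / %): 0.667: 20.2, 79.5; 2.00: 28.6, 71.8; 4.00: 29.1, 69.4; 6.00: 29.7, 69.4; 8.00: 29.6, 70.9

(scatter of a reading: 0.5 percentage points)



- amount of target in the flask at 10 min, in percent of the starting material charged
- amount of starting material in the flask at 10 min, in percent of the starting material charged

Late end: I read from the larch and oak runs that one starting material went with one second substrate. The larch target levelled at 85.7% against 85.0% for the second substrate charged, the oak target at 29.6% against 30.0%. In the flask second substrate was the limiting reagent, so I put the ceiling at 60.0%.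

Early end: in the oak run, with starting material in excess, I read 0.653 min from the target at 2.00 min. I called this the clearing time τ, the time for second substrate to fall by a factor e with starting material in excess. I guessed that τ stretches as live catalyst shrinks, live catalyst L being free enzyme charged less impurity charged, here 1.80 µM.

Joining them, I took target at time t as the ceiling less the ceiling times e^(−t/τ). By this reckoning the flask had 15.3 clearing times, so I committed to 60.0% target and 40.0% starting material.

The weak link was τ, since oak held more starting material. I reforged it from the larch reading at 2.50 min, which gave 1.10 min, longer than the oak value. This larch value was still shorter than 10 min, so I kept my answer.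

The forecast gave 60% target and 40% starting material, on the ground that “every run goes as far as its limiting reagent allows”.

The flask gave 60.0% target and 40.0% starting material. Spent catalyst stood at 55.0% of the catalyst charged. At 1.00 min, the oak τ gave 21.6% of second substrate left, and the flask held 30.6%.

    first complex ⇌ loaded enzyme + first product (K = 0.0550 M, k = 2000 s⁻¹)
    second substrate + loaded enzyme ⇌ second complex (K = 27.0 M⁻¹, k = 42000 M⁻¹ s⁻¹)
    starting material + free enzyme ⇌ first complex (K = 460 M⁻¹, k = 14000 M⁻¹ s⁻¹)
    second complex → free enzyme + target (k = 1200 s⁻¹)
    free enzyme + impurity → spent catalyst (k = 1.60 × 10⁵ M⁻¹ s⁻¹)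

In the neighbour with 0.0037 mM of impurity, I reckoned L at 0.300 µM, which stretches the oak τ to 3.92 min and gives 55.3% target at 10 min. That neighbour gave 54.7%.

Readings and results are calculated on assumed constants.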